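## Plan

- Labels: five-membered ring C1(CH3)–C2–C3–C4(OH)(iPr)–C5(H); seven-membered ring C5–C6(OAr)–C7(=O)–C8(OH)(CH3)–C9(OH)–C10–C1. β is the face of the C1 methyl, α the opposite face.
- Cuts, in retrosynthetic order: the O6 acyl bond; both C–O bonds at C8 and C9 (back to a C8=C9 enone); C7–C8 and C8–C9, which lifts out C8 with its methyl; C6–O together with C5–H; C4–iPr; the C4 carbonyl oxygen; C5=C6 and C1–C10.
- Enabling feature: C8 is a CH3–C unit held only between the C7 carbonyl and C9. The seven-membered ring is therefore the six-membered ketone C1–C5–C6–C7–C9–C10 plus one carbene carbon pushed into the C7=C9 bond of its silyl enol ether.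
- Forward order: the five-membered ring is bought, the six-membered ring is annulated onto it (Michael addition, aldol condensation), and the seven-membered ring arises last by one-carbon enlargement; acylation and dihydroxylation finish the route.
- Stereochemistry: C1 comes from an (S)-1-phenylethylamine-controlled Michael addition; C4, then C5 with C6, then C8 with C9 are each set by attack on the face opposite the C1 methyl.

Key step: step 13

Remark: 2-methylcyclopentanone is used as the racemate, because its stereocentre equilibrates through the imine–enamine pair in steps 1 and 2. Bicyclic intermediates before step 13 carry the labels C1–C7, C9 and C10 (no C8) and are named as hydrindanes; from step 13 on, "daucane" means the 5/7 skeleton labelled above.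

## Route

Step 1
Reactants: 1 2-methylcyclopentanone; 2 (S)-1-phenylethylamine
Product: 3 (S)-N-(2-methylcyclopentylidene)-1-phenylethanamine
Conditions: TsOH (cat.), toluene, 110 °C, Dean–Stark
Reagents that add atoms: none
Why: Acid-catalysed imine condensation driven by azeotropic removal of water; no stereocentre is fixed, since the ring methyl centre stays labile through imine–enamine tautomerism.

Step 2
Reactants: 3 (S)-N-(2-methylcyclopentylidene)-1-phenylethanamine; 4 but-3-en-2-one
Product: 6 (R)-2-methyl-2-(3-oxobutyl)cyclopentanone, via Michael-adduct imine 5 (not isolated)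
Conditions: 4, THF, 25 °C; then 20% aq AcOH, 25 °C
Reagents that add atoms: water, O
Why: Asymmetric Michael addition through the more substituted secondary enamine tautomer (aza-ene-type), in which the enone is delivered to the enamine face remote from the phenyl group of the auxiliary, should set the C1 quaternary centre as R with high enantiomeric excess; mild hydrolysis then releases the 1,5-diketone and the amine.

Step 3
Reactants: 6 (R)-2-methyl-2-(3-oxobutyl)cyclopentanone
Product: 8 (R)-7a-methyl-1,2,3,6,7,7a-hexahydro-5H-inden-5-one (C7 ketone, C5=C6), via cis-fused aldol ketol 7 (not isolated)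
Conditions: KOH, MeOH, 65 °C
Reagents that add atoms: none
Why: Intramolecular aldol condensation (second stage of a Robinson annulation): the methyl ketone enolate closes the six-membered ring onto the ring carbonyl (6-enolexo-exo-trig) and the ketol dehydrates to the conjugated enone, leaving C1 untouched.

Step 4
Reactants: 8 (R)-7a-methyl-1,2,3,6,7,7a-hexahydro-5H-inden-5-one
Product: 10 1β-methylhydrind-5-ene-4,7-dione, via C4 tert-butylperoxy enone 9 (not isolated)
Conditions: Pd(OH)2/C (cat.), t-BuOOH, K2CO3, CH2Cl2, 25 °C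
Reagents that add atoms: tert-butyl hydroperoxide, CC(C)(C)OO
Why: Palladium-catalysed γ-oxidation of an enone to the 1,4-enedione: the tert-butylperoxy radical functionalises the only γ-methylene (C4), and base-induced loss of tert-butanol from the peroxide (Kornblum–DeLaMare-type) gives the C4 ketone.

Step 5
Reactants: 10 1β-methylhydrind-5-ene-4,7-dione
Product: 11 7β-hydroxy-1β-methylhydrind-5-en-4-one
Conditions: NaBH4 (0.3 equiv), CeCl3·7H2O, MeOH, −78 °C
Reagents that add atoms: none
Why: Luche 1,2-reduction with a deficiency of hydride should take the six-ring carbonyl C7 (flanked by CH2 and CH) in preference to the cyclopentanone carbonyl C4 (flanked by the fully substituted C5, and gaining torsional strain on rehybridisation); axial hydride delivery anti to the C1 methyl gives the 7β alcohol, a centre that is removed again in step 11.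

Step 6
Reactants: 11 7β-hydroxy-1β-methylhydrind-5-en-4-one
Product: 12 1β-methyl-7β-(triethylsilyloxy)hydrind-5-en-4-one
Conditions: Et3SiCl, imidazole, CH2Cl2, 0 °C
Reagents that add atoms: chlorotriethylsilane, CC[Si](Cl)(CC)CC
Why: Standard imidazole-mediated silylation of a secondary allylic alcohol; no stereocentre changes.

Step 7
Reactants: 12 1β-methyl-7β-(triethylsilyloxy)hydrind-5-en-4-one; 13 isopropylmagnesium chloride
Product: 14 4α-isopropyl-1β-methyl-7β-(triethylsilyloxy)hydrind-5-en-4β-ol
Conditions: 13, CeCl3 (anhydrous), THF, −78 → 0 °C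
Reagents that add atoms: none
Why: Organocerium 1,2-addition to a hindered, enolisable enone (CeCl3 suppresses enolisation, β-hydride reduction and conjugate addition); the reagent should approach C4 on the α face, away from the C1 methyl that sits over the β face of the five-membered ring, giving 4β-OH and 4α-iPr.

Step 8
Reactants: 14 4α-isopropyl-1β-methyl-7β-(triethylsilyloxy)hydrind-5-en-4β-ol
Product: 16 4α-isopropyl-1β-methyl-7β-(triethylsilyloxy)-5α-hydrindane-4β,6α-diol, via C6 alkylborane 15 (not isolated)
Conditions: BH3·THF, THF, 0 → 25 °C; then NaBO3·4H2O, H2O, 25 °C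
Reagents that add atoms: sodium perborate, [Na+].[Na+].O[B-]1(O)OO[B-](O)(O)OO1
Why: Hydroboration–oxidation: syn addition of H to C5 and B to the less substituted C6 on the α face, anti to the angular methyl and to both allylic β-oxygen substituents, sets 5α-H (trans ring fusion) and, with retention in the mild perborate oxidation, 6α-OH.

Step 9
Reactants: 16 4α-isopropyl-1β-methyl-7β-(triethylsilyloxy)-5α-hydrindane-4β,6α-diol
Product: 17 6α-(tert-butyldimethylsilyloxy)-4α-isopropyl-1β-methyl-7β-(triethylsilyloxy)-5α-hydrindan-4β-ol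
Conditions: TBSOTf (1.1 equiv), 2,6-lutidine, CH2Cl2, −78 °C
Reagents that add atoms: tert-butyldimethylsilyl triflate, CC(C)(C)[Si](C)(C)OS(=O)(=O)C(F)(F)F
Why: Silyl triflate silylation, in which the secondary C6 hydroxyl should react far faster than the tertiary C4 hydroxyl at low temperature.

Step 10
Reactants: 17 6α-(tert-butyldimethylsilyloxy)-4α-isopropyl-1β-methyl-7β-(triethylsilyloxy)-5α-hydrindan-4β-ol
Product: 18 6α-(tert-butyldimethylsilyloxy)-4α-isopropyl-1β-methyl-5α-hydrindane-4β,7β-diol
Conditions: PPTS (cat.), MeOH/CH2Cl2, 0 °C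
Reagents that add atoms: none
Why: Selective acid-catalysed methanolysis, since a secondary triethylsilyl ether is cleaved much faster than a tert-butyldimethylsilyl ether.

Step 11
Reactants: 18 6α-(tert-butyldimethylsilyloxy)-4α-isopropyl-1β-methyl-5α-hydrindane-4β,7β-diol
Product: 19 6α-(tert-butyldimethylsilyloxy)-4β-hydroxy-4α-isopropyl-1β-methyl-5α-hydrindan-7-one
Conditions: Dess–Martin periodinane, pyridine, CH2Cl2, 25 °C
Reagents that add atoms: none
Why: Dess–Martin oxidation of the only secondary alcohol under buffered conditions; the tertiary alcohol is inert and the equatorial 6α-silyloxy centre is the stable epimer next to the new ketone.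

Step 12
Reactants: 19 6α-(tert-butyldimethylsilyloxy)-4β-hydroxy-4α-isopropyl-1β-methyl-5α-hydrindan-7-one
Product: 20 6α-(tert-butyldimethylsilyloxy)-4α-isopropyl-1β-methyl-4β,7-bis(trimethylsilyloxy)-5α-hydrind-7(9)-ene (C7=C9 silyl enol ether)
Conditions: LiN(iPr)2 (2.5 equiv), THF, −78 °C; Me3SiCl, Et3N, −78 → 25 °C
Reagents that add atoms: chlorotrimethylsilane, C[Si](C)(C)Cl
Why: Kinetic enolate formation and O-silylation: the amide base removes a C9 methylene proton and not the hindered C6–H that carries the silyloxy group, and the chlorosilane caps both the enolate and the C4 alkoxide.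

Step 13
Reactants: 20 C7=C9 silyl enol ether; 21 1,1-dichloroethane
Product: 23 6α-(tert-butyldimethylsilyloxy)-4β-(trimethylsilyloxy)dauc-8-en-7-one (trans-fused 2-methylcyclohept-2-enone), via endo-chloro siloxycyclopropane 22 (not isolated)
Conditions: 21 (excess), n-BuLi, Et2O, −40 °C; then toluene, pyridine (cat.), 110 °C
Reagents that add atoms: none
Why: n-BuLi deprotonates 21 to 1,1-dichloroethyllithium, which loses LiCl and transfers chloro(methyl)carbene to the electron-rich C7=C9 enol ether in a concerted [2+1] addition that forms C7–C8 and C8–C9 and closes the three-membered ring of a bicyclo[4.1.0] unit (22). On heating, the chloride cis to the ring bonds ionises with disrotatory, oxygen-assisted cyclopropyl-to-allyl opening that cleaves C7–C9, and chloride then takes the silyl group from the silyloxyallyl cation to leave the 2-methylcyclohept-2-enone; the seven-membered ring thus arises by breaking the internal bond of the bicycle and not by a new closure. The closest known reaction type is the halocarbene ring enlargement of cyclic silyl enol ethers to one-carbon-homologated 2-substituted cycloalkenones. No stereocentre is created in 23 (the cyclopropane centres are transient, with approach expected on the α face anti to the axial C1 methyl), and C1, C4, C5 and C6 are not touched. The step needs the enol ether on the C9 side (fixed in step 12), reaction at the enol ether only (it is the sole alkene and the C4 oxygen is capped), and chloride endo so that the ring bonds can rotate inward, which is the usual preference of lithium chlorocarbenoids and leaves the methyl group exo.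

Step 14
Reactants: 23 6α-(tert-butyldimethylsilyloxy)-4β-(trimethylsilyloxy)dauc-8-en-7-one
Product: 24 4β,6α-dihydroxydauc-8-en-7-one
Conditions: HF·pyridine, THF, 0 → 25 °C
Reagents that add atoms: none
Why: Fluoride-mediated desilylation under mildly acidic conditions removes both silyl ethers without the base-induced epimerisation or ketol shift that could threaten C6.

Step 15
Reactants: 24 4β,6α-dihydroxydauc-8-en-7-one; 25 4-(benzyloxy)benzoyl chloride
Product: 26 6α-[4-(benzyloxy)benzoyloxy]-4β-hydroxydauc-8-en-7-one
Conditions: 25, pyridine, DMAP (cat.), CH2Cl2, 0 → 25 °C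
Reagents that add atoms: none
Why: DMAP-catalysed acylation of the secondary C6 hydroxyl with an acid chloride; the tertiary C4 hydroxyl should not react.

Step 16
Reactants: 26 6α-[4-(benzyloxy)benzoyloxy]-4β-hydroxydauc-8-en-7-one
Product: 27 6α-[4-(benzyloxy)benzoyloxy]-4β,8α,9α-trihydroxydaucan-7-one
Conditions: OsO4 (cat.), NMO, citric acid, t-BuOH/H2O, 25 °C
Reagents that add atoms: osmium tetroxide, O=[Os](=O)(=O)=O; N-methylmorpholine N-oxide, C[N+]1([O-])CCOCC1; water, O
Why: Catalytic OsO4 cis-dihydroxylation: suprafacial [3+2] addition to C8=C9 on the α face, anti to the axial C1 methyl (the C6 ester is pseudo-equatorial and leaves that face open), should set 8α-OH and 9α-OH in one event; citric acid keeps the electron-poor enone reactive and the medium non-basic.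

Step 17
Reactants: 27 6α-[4-(benzyloxy)benzoyloxy]-4β,8α,9α-trihydroxydaucan-7-one
Product: 28 6α-(4-hydroxybenzoyloxy)-4β,8α,9α-trihydroxydaucan-7-one (CNP0241001.1)
Conditions: H2 (1 atm), Pd/C, EtOAc, 25 °C
Reagents that add atoms: none
Why: Hydrogenolysis of the benzyl aryl ether under neutral conditions; the ketone, the ester and the alcohols are inert and no alkene remains.

## Compound list

1 | 2-methylcyclopentanone (racemic) | CC1CCCC1=O | starting material
2 | (S)-1-phenylethylamine | C[C@H](N)c1ccccc1 | starting material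
3 | (S)-N-(2-methylcyclopentylidene)-1-phenylethanamine (ring methyl centre unfixed) | C[C@H](N=C1CCCC1C)c1ccccc1 | intermediate
4 | but-3-en-2-one (methyl vinyl ketone) | CC(=O)C=C | starting material
5 | Michael-adduct imine: (S)-1-phenylethyl imine of (R)-2-methyl-2-(3-oxobutyl)cyclopentanone (not isolated) | C[C@H](N=C1CCC[C@]1(C)CCC(C)=O)c1ccccc1 | intermediate
6 | (R)-2-methyl-2-(3-oxobutyl)cyclopentanone | O=C1CCC[C@]1(C)CCC(C)=O | intermediate
7 | cis-fused aldol ketol, 5β-hydroxy-1β-methylhydrindan-7-one (not isolated) | O=C1C[C@]2(O)CCC[C@]2(C)CC1 | intermediate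
8 | (R)-7a-methyl-1,2,3,6,7,7a-hexahydro-5H-inden-5-one (C7 ketone, C5=C6) | O=C1C=C2CCC[C@]2(C)CC1 | intermediate
9 | C4 tert-butylperoxy derivative of 8 (either C4 epimer, not isolated) | CC(C)(C)OOC1CC[C@]2(C)CCC(=O)C=C12 | intermediate
10 | 1β-methylhydrind-5-ene-4,7-dione (7a-methyl-1,2,7,7a-tetrahydro-3H-indene-3,5(6H)-dione) | O=C1CC[C@]2(C)CCC(=O)C=C12 | intermediate
11 | 7β-hydroxy-1β-methylhydrind-5-en-4-one | O=C1CC[C@]2(C)CC[C@@H](O)C=C12 | intermediate
12 | 1β-methyl-7β-(triethylsilyloxy)hydrind-5-en-4-one | O=C1CC[C@]2(C)CC[C@@H](O[Si](CC)(CC)CC)C=C12 | intermediate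
13 | isopropylmagnesium chloride | CC(C)[Mg]Cl | starting material
14 | 4α-isopropyl-1β-methyl-7β-(triethylsilyloxy)hydrind-5-en-4β-ol | CC(C)[C@]1(O)CC[C@]2(C)CC[C@@H](O[Si](CC)(CC)CC)C=C21 | intermediate
15 | C6 alkylborane (6α-boryl, 5α-H; not isolated) | CC(C)[C@]1(O)CC[C@]2(C)CC[C@@H](O[Si](CC)(CC)CC)[C@H](B)[C@H]21 | intermediate
16 | 4α-isopropyl-1β-methyl-7β-(triethylsilyloxy)-5α-hydrindane-4β,6α-diol | CC(C)[C@]1(O)CC[C@]2(C)CC[C@@H](O[Si](CC)(CC)CC)[C@H](O)[C@H]21 | intermediate
17 | 6α-(tert-butyldimethylsilyloxy)-4α-isopropyl-1β-methyl-7β-(triethylsilyloxy)-5α-hydrindan-4β-ol | CC(C)[C@]1(O)CC[C@]2(C)CC[C@@H](O[Si](CC)(CC)CC)[C@H](O[Si](C)(C)C(C)(C)C)[C@H]21 | intermediate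
18 | 6α-(tert-butyldimethylsilyloxy)-4α-isopropyl-1β-methyl-5α-hydrindane-4β,7β-diol | CC(C)[C@]1(O)CC[C@]2(C)CC[C@@H](O)[C@H](O[Si](C)(C)C(C)(C)C)[C@H]21 | intermediate
19 | 6α-(tert-butyldimethylsilyloxy)-4β-hydroxy-4α-isopropyl-1β-methyl-5α-hydrindan-7-one | CC(C)[C@]1(O)CC[C@]2(C)CCC(=O)[C@H](O[Si](C)(C)C(C)(C)C)[C@H]21 | intermediate
20 | C7=C9 silyl enol ether: 6α-(tert-butyldimethylsilyloxy)-4α-isopropyl-1β-methyl-4β,7-bis(trimethylsilyloxy)-5α-hydrind-7(9)-ene | CC(C)[C@]1(O[Si](C)(C)C)CC[C@]2(C)CC=C(O[Si](C)(C)C)[C@H](O[Si](C)(C)C(C)(C)C)[C@H]21 | intermediate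
21 | 1,1-dichloroethane | CC(Cl)Cl | starting material
22 | siloxycyclopropane with C8(Cl)(CH3) bridging C7 and C9 on the α face, chloride endo (not isolated) | CC(C)[C@]1(O[Si](C)(C)C)CC[C@]2(C)C[C@@H]3[C@](C)(Cl)[C@]3(O[Si](C)(C)C)[C@H](O[Si](C)(C)C(C)(C)C)[C@H]21 | intermediate
23 | 6α-(tert-butyldimethylsilyloxy)-4β-(trimethylsilyloxy)dauc-8-en-7-one | CC(C)[C@]1(O[Si](C)(C)C)CC[C@]2(C)CC=C(C)C(=O)[C@H](O[Si](C)(C)C(C)(C)C)[C@H]21 | intermediate
24 | 4β,6α-dihydroxydauc-8-en-7-one | CC(C)[C@]1(O)CC[C@]2(C)CC=C(C)C(=O)[C@H](O)[C@H]21 | intermediate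
25 | 4-(benzyloxy)benzoyl chloride | O=C(Cl)c1ccc(OCc2ccccc2)cc1 | starting material
26 | 6α-[4-(benzyloxy)benzoyloxy]-4β-hydroxydauc-8-en-7-one | CC(C)[C@]1(O)CC[C@]2(C)CC=C(C)C(=O)[C@H](OC(=O)c3ccc(OCc4ccccc4)cc3)[C@H]21 | intermediate
27 | 6α-[4-(benzyloxy)benzoyloxy]-4β,8α,9α-trihydroxydaucan-7-one | CC(C)[C@]1(O)CC[C@]2(C)C[C@H](O)[C@](C)(O)C(=O)[C@H](OC(=O)c3ccc(OCc4ccccc4)cc3)[C@H]21 | intermediate
28 | 6α-(4-hydroxybenzoyloxy)-4β,8α,9α-trihydroxydaucan-7-one (1β-CH3, 5α-H; CNP0241001.1) | CC(C)[C@]1(O)CC[C@]2(C)C[C@H](O)[C@](C)(O)C(=O)[C@H](OC(=O)c3ccc(O)cc3)[C@H]21 | target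

## Step count and risks

Total step count: 17. Longest linear sequence: 17 steps (1 → 28); compounds 2, 4, 13, 21 and 25 are bought.

Steps most likely to fail:

1. Step 13. Part of the carbenoid may add with chloride exo, and that epimer cannot ionise with inward rotation of the ring bonds, so material would stall at the cyclopropane stage; n-BuLi may also attack the substrate before it meets 21. The fallback sets out from 20 and returns at 23. Dibromocarbene (CHBr3, KOt-Bu, pentane, −20 °C) is added to the enol ether to give the 8,8-dibromo siloxycyclopropane F1, in which one bromide is necessarily endo. Warming in toluene with pyridine opens it, with loss of bromotrimethylsilane, to the 2-bromocyclohept-2-enone F2. Stille methylation (Me4Sn, Pd(PPh3)4, CuI, DMF, 60 °C) then gives 23. The same C7–C8 and C8–C9 bonds form by carbene addition and the same ring is enlarged; only the methyl group arrives in a separate coupling.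

2. Step 5. Hydride may not discriminate well enough between the C7 and C4 carbonyls of the enedione, or reduction may run on to the diol. The fallback sets out from 8 and returns at 12; it reduces the C7 carbonyl before the C4 oxygen exists, so no two carbonyls compete. Luche reduction of 8 gives the 7β allylic alcohol F3, and silylation (Et3SiCl, imidazole) gives the triethylsilyl ether F4. Allylic hydroxylation with SeO2 (cat.) and t-BuOOH in CH2Cl2 (ene reaction followed by [2,3] shift, which functionalises the CH2 on the more substituted alkene terminus, C4) gives the C4 alcohol F5. Dess–Martin oxidation then gives 12.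

3. Step 16. Osmylation of the flexible seven-membered enone may show poor facial selectivity and deliver some β-diol. The fallback sets out from 24 and returns at 27; it dihydroxylates before acylation, so that the free 6α-hydroxyl can steer the oxidant. OsO4 (cat.) with Me3NO·2H2O in CH2Cl2, a non-coordinating medium in which the hydroxyl hydrogen-bonds to the oxidant, should give the 4β,6α,8α,9α-tetraol F6. 2,2-Dimethoxypropane with PPTS masks the cis-8,9-diol as the acetonide F7. Acylation of O6 with 25 (pyridine, DMAP) gives the acetonide ester F8, and aqueous acetic acid at 40 °C removes the acetonide to give 27.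

## Further compounds

F1 | step 13 | 8,8-dibromo siloxycyclopropane (C8 bridging C7 and C9 on the α face) | CC(C)[C@]1(O[Si](C)(C)C)CC[C@]2(C)C[C@@H]3C(Br)(Br)[C@]3(O[Si](C)(C)C)[C@H](O[Si](C)(C)C(C)(C)C)[C@H]21
F2 | step 13 | 8-bromo-6α-(tert-butyldimethylsilyloxy)-4β-(trimethylsilyloxy)-8-nordauc-8-en-7-one (2-bromocyclohept-2-enone) | CC(C)[C@]1(O[Si](C)(C)C)CC[C@]2(C)CC=C(Br)C(=O)[C@H](O[Si](C)(C)C(C)(C)C)[C@H]21
F3 | step 5 | 1β-methylhydrind-5-en-7β-ol | O[C@H]1C=C2CCC[C@]2(C)CC1
F4 | step 5 | 1β-methyl-7β-(triethylsilyloxy)hydrind-5-ene | CC[Si](CC)(CC)O[C@H]1C=C2CCC[C@]2(C)CC1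
F5 | step 5 | 1β-methyl-7β-(triethylsilyloxy)hydrind-5-en-4-ol (either C4 epimer) | CC[Si](CC)(CC)O[C@H]1C=C2C(O)CC[C@]2(C)CC1
F6 | step 16 | 4β,6α,8α,9α-tetrahydroxydaucan-7-one | CC(C)[C@]1(O)CC[C@]2(C)C[C@H](O)[C@](C)(O)C(=O)[C@H](O)[C@H]21
F7 | step 16 | 8α,9α-O-isopropylidene-4β,6α-dihydroxydaucan-7-one | CC(C)[C@]1(O)CC[C@]2(C)C[C@@H]3OC(C)(C)O[C@]3(C)C(=O)[C@H](O)[C@H]21
F8 | step 16 | 6α-[4-(benzyloxy)benzoyloxy]-8α,9α-O-isopropylidene-4β-hydroxydaucan-7-one | CC(C)[C@]1(O)CC[C@]2(C)C[C@@H]3OC(C)(C)O[C@]3(C)C(=O)[C@H](OC(=O)c4ccc(OCc5ccccc5)cc4)[C@H]21
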